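**Retrosynthetic overview**

1. Both arenes come from 4-iodo-2-methoxyphenol 1 and the whole C7 chain from hept-1-en-6-yne 2; the target is acyclic, so no ring is formed at any stage.
2. C1–aryl bond: Sonogashira coupling of 1 with 2 gives enyne 3.
3. C7–aryl bond: 9-BBN hydroboration of the terminal olefin (borane 4) and B-alkyl Suzuki coupling with a second 1 give the 1,7-diarylhept-1-yne 5.
4. Key disconnection, the C3–O bond of the ketone: a redox-neutral isomerising hydration of 5 (through allene 6 and allylic alcohol 7) puts the only new oxygen on C3 and gives target 8 without protecting groups.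

Assumption: the target has no stereocentre and no stereogenic double bond, so it is achiral and no stereocontrol is needed; hept-1-en-6-yne is taken as a catalogue reagent.

**Route**

Step 1
Reactants: 1 4-iodo-2-methoxyphenol; 2 hept-1-en-6-yne (1.2 equiv)
Product: 3 4-(hept-6-en-1-yn-1-yl)-2-methoxyphenol
Conditions: PdCl2(PPh3)2 (2 mol%), CuI (4 mol%), Et3N (3 equiv), degassed THF, rt to 40 °C
Reagents that add atoms: none
Why: Sonogashira coupling; the aryl iodide adds to Pd(0) readily even with the free phenol, the copper acetylide of 2 transmetalates cleanly, and the remote terminal olefin is inert here; no stereocentre is formed.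

Step 2
Reactants: 3 4-(hept-6-en-1-yn-1-yl)-2-methoxyphenol; 1 4-iodo-2-methoxyphenol (1.05 equiv)
Product: 5 4,4'-(hept-1-yne-1,7-diyl)bis(2-methoxyphenol), via bis-9-BBN alkylborane 4 (not isolated)
Conditions: 9-BBN-H (2.1 equiv), THF, 0 °C to rt; then 1, PdCl2(dppf) (3 mol%), aq. K3PO4 (3 M, 4 equiv), THF–DMF, 60 °C
Reagents that add atoms: none
Why: 9-BBN adds anti-Markovnikov to the terminal olefin much faster than to the internal aryl alkyne (the second equivalent is taken up by the phenol O–H as a borinate that hydrolyses in the basic aqueous stage), and the primary B-alkyl-9-BBN then undergoes B-alkyl Suzuki–Miyaura coupling with the aryl iodide; no stereocentre is formed.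

Step 3
Reactants: 5 4,4'-(hept-1-yne-1,7-diyl)bis(2-methoxyphenol)
Product: 8 1,7-bis(4-hydroxy-3-methoxyphenyl)heptan-3-one, via aryl allene 6 (not isolated), via allylic alcohol 7 (not isolated)
Conditions: [Rh(cod)Cl]2 (2.5 mol%), DPEphos (6 mol%), PPTS (10 mol%), H2O (10 equiv), 1,4-dioxane, 90 °C, Ar
Reagents that add atoms: water, O
Why: Proposed new method: a redox-neutral isomerising hydration (hydrative 1,3-transposition) of a 1-aryl-1-alkyne in one Rh–H manifold – Rh(I)/H+ gives Rh(III)–H, which hydrometalates the alkyne and β-hydride-eliminates toward the only propargylic CH2 (C3) to give allene 6, re-insertion gives a 1-aryl-3-alkyl π-allyl rhodium that water captures at C3 (the terminus remote from the arene, keeping styrene conjugation; the benzylic regioisomer and any phenol O-allyl adducts can re-ionise and drain back), and the same Rh–H isomerises allylic alcohol 7 through its enol to ketone 8 as the thermodynamic sink; the closest known reaction types are the Rh(I)/DPEphos/acid redox-neutral coupling of alkynes with carboxylic acids to allylic esters via allene and π-allyl intermediates and the Rh- or Ru-catalysed redox isomerisation of allylic alcohols to ketones, while water as the nucleophile, a non-methyl internal alkyne and the merger of the two cycles are untested; the transient C3 stereocentre of 7 is racemic and is erased in the product.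

**Compound list**

1 | 4-iodo-2-methoxyphenol | COc1cc(I)ccc1O | starting material
2 | hept-1-en-6-yne | C=CCCCC#C | starting material
3 | 4-(hept-6-en-1-yn-1-yl)-2-methoxyphenol | COc1cc(C#CCCCC=C)ccc1O | intermediate
4 | 9-{2-methoxy-4-[7-(9-borabicyclo[3.3.1]nonan-9-yl)hept-1-yn-1-yl]phenoxy}-9-borabicyclo[3.3.1]nonane (C-alkyl borane with the phenol capped as its 9-BBN borinate) | COc1cc(C#CCCCCCB2C3CCCC2CCC3)ccc1OB1C2CCCC1CCC2 | intermediate (not isolated)
5 | 4,4'-(hept-1-yne-1,7-diyl)bis(2-methoxyphenol) | COc1cc(C#CCCCCCc2ccc(O)c(OC)c2)ccc1O | intermediate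
6 | 4,4'-(hepta-1,2-diene-1,7-diyl)bis(2-methoxyphenol), racemic allene | COc1cc(C=C=CCCCCc2ccc(O)c(OC)c2)ccc1O | intermediate (not isolated)
7 | (E)-1,7-bis(4-hydroxy-3-methoxyphenyl)hept-1-en-3-ol, racemic | COc1cc(/C=C/C(O)CCCCc2ccc(O)c(OC)c2)ccc1O | intermediate (not isolated)
8 | 1,7-bis(4-hydroxy-3-methoxyphenyl)heptan-3-one | COc1cc(CCCCC(=O)CCc2ccc(O)c(OC)c2)ccc1O | target

**Step count and risks**

Total steps: 3. Longest linear sequence: 3 (1 + 2 → 3 → 5 → 8).

The three steps most likely to fail, most risky first:

Step 3 (proposed new isomerising hydration). The likely failures are ordinary Markovnikov hydration of the electron-rich aryl alkyne to the 1-aryl ketone, C–O formation at the benzylic terminus of the π-allyl (also leading to the 1-ketone), or stalling at the 1-aryl-1,3-diene. The fallback uses known chemistry, sets out from 5 and comes back to the route at 8. Both phenols of 5 are acetylated (Ac2O, pyridine, cat. DMAP) to hept-1-yne-1,7-diylbis(2-methoxy-4,1-phenylene) diacetate F1. The propargylic CH2 is then oxidised to the ynone by a known metal/TBHP propargylic oxidation (Rh2(cap)4 cat., aq. TBHP, 40 °C) to give (3-oxohept-1-yne-1,7-diyl)bis(2-methoxy-4,1-phenylene) diacetate F2; the benzylic C7 methylene is the competing site and is less activated once the arene carries an acetate. The triple bond is hydrogenated (H2, Pd/C, EtOAc) to (3-oxoheptane-1,7-diyl)bis(2-methoxy-4,1-phenylene) diacetate F3, and methanolysis (K2CO3, MeOH) releases 8.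

Step 2 (hydroboration/B-alkyl Suzuki on a free phenol that also carries an alkyne). The likely failures are borane consumption by the phenol, partial hydroboration of the alkyne by the excess 9-BBN, or protodeboronation. The fallback reverses the order of the two couplings; it sets out from 2 and comes back at 5, bypassing 3. The alkyne of 2 is masked first (n-BuLi, THF, −78 °C; TIPSOTf) as triisopropyl(hept-6-en-1-yn-1-yl)silane F4. Hydroboration of this phenol-free olefin with 9-BBN (1.1 equiv) gives 9-[7-(triisopropylsilyl)hept-6-yn-1-yl]-9-borabicyclo[3.3.1]nonane F5, which is coupled in the same flask with 1 (PdCl2(dppf), aq. K3PO4, 60 °C) to 2-methoxy-4-[7-(triisopropylsilyl)hept-6-yn-1-yl]phenol F6. Desilylation (TBAF, THF) gives 4-(hept-6-yn-1-yl)-2-methoxyphenol F7, and a Sonogashira coupling of this terminal alkyne with 1 (PdCl2(PPh3)2, CuI, Et3N) gives 5.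

Step 1 (Sonogashira with a volatile enyne and an electron-rich iodophenol). The likely failures are Glaser homocoupling of 2 or sluggish coupling. The fallback inverts the polarity of the partners; it sets out from 2 and comes back at 3. Compound 2 is brominated at the alkyne terminus (NBS, cat. AgNO3, acetone) to 7-bromohept-1-en-6-yne F8. This alkynyl bromide is coupled in a copper-free Suzuki–Miyaura reaction with commercial 2-methoxy-4-(4,4,5,5-tetramethyl-1,3,2-dioxaborolan-2-yl)phenol (Pd(PPh3)4, K2CO3, aq. THF, 50 °C) to give 3.

**Further compounds**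

F1 | step 3 | hept-1-yne-1,7-diylbis(2-methoxy-4,1-phenylene) diacetate | COc1cc(C#CCCCCCc2ccc(OC(C)=O)c(OC)c2)ccc1OC(C)=O
F2 | step 3 | (3-oxohept-1-yne-1,7-diyl)bis(2-methoxy-4,1-phenylene) diacetate | COc1cc(C#CC(=O)CCCCc2ccc(OC(C)=O)c(OC)c2)ccc1OC(C)=O
F3 | step 3 | (3-oxoheptane-1,7-diyl)bis(2-methoxy-4,1-phenylene) diacetate | COc1cc(CCC(=O)CCCCc2ccc(OC(C)=O)c(OC)c2)ccc1OC(C)=O
F4 | step 2 | triisopropyl(hept-6-en-1-yn-1-yl)silane | C=CCCCC#C[Si](C(C)C)(C(C)C)C(C)C
F5 | step 2 | 9-[7-(triisopropylsilyl)hept-6-yn-1-yl]-9-borabicyclo[3.3.1]nonane | CC(C)[Si](C#CCCCCCB1C2CCCC1CCC2)(C(C)C)C(C)C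
F6 | step 2 | 2-methoxy-4-[7-(triisopropylsilyl)hept-6-yn-1-yl]phenol | COc1cc(CCCCCC#C[Si](C(C)C)(C(C)C)C(C)C)ccc1O
F7 | step 2 | 4-(hept-6-yn-1-yl)-2-methoxyphenol | COc1cc(CCCCCC#C)ccc1O
F8 | step 1 | 7-bromohept-1-en-6-yne | C=CCCCC#CBr
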